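(The numbers in the tables were generated by integration from invented constants; scatter was added.)

The trap in this flask is to watch D, the substrate, which is charged at twice the reagent J. The suspected round of the catalyst L takes one D and one J for each X, so J is the limiting reagent and X can reach 0.0500 M, not 0.10 M.

- north-east: D 0.10 M; J 0.050 M; L 0.72 mM; the very flask that is asked about, followed so far
- flask: D 0.10 M; J 0.0500 M; L 0.72 mM; time 15 min

north-east run (percent of the D charged)

| time / min | X / % | D / % |
|---|---|---|
| 0.417 | 4.5 | 96.5 |
| 1.33 | 11.7 | 88.6 |
| 2.00 | 15.7 | 83.4 |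
| 3.00 | 22.5 | 77.9 |
| 5.00 | 31.7 | 67.9 |
| 6.00 | 35.1 | 63.1 |

(standard deviation of a reading: 0.5 percentage points)

- on the list of suspects stand: Z -> G; G -> L + X; D + L -> E; L <-> Q; J + E <-> Z

- concentration of X at 15 min, in M
- concentration of D at 15 min, in M
- concentration of J at 15 min, in M

J is not read, but each X made has used one J, so J left is the charge less X. I carry the J clock, the natural log of J charged over J left, divided by the time: 0.202 min⁻¹ at 6.00 min, as a reading. At 1.33 min it reads 0.200 min⁻¹. Between those readings D falls by a factor of 1.40, but the clock moves by a factor of only 1.01. So I treat J as pseudo-first-order, like a first-order lag with half-life 3.44 min, and take E, the form of the catalyst that J enters, as the resting state.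

Held to 15 min, the clock leaves 0.00242 M of J, which gives 0.0476 M of X and 0.0524 M of D.

The forecast, reasoning that “the rate is first order in J and roughly zero order in D”, gives 0.0473 M of X, 0.052 M of D and 0.0027 M of J, more J than mine.

The flask gives 0.0480 M of X, 0.0513 M of D and 0.00203 M of J.

    Z → G (k = 2.06 s⁻¹)
    G → L + X (k = 4.00 s⁻¹)
    D + L → E (k = 71.1 M⁻¹ s⁻¹)
    L ⇌ Q (K = 1.78, k = 0.00215 s⁻¹)
    J + E ⇌ Z (K = 10.0 M⁻¹, k = 7.29 M⁻¹ s⁻¹)

In this flask at 15 min the clock stands at 0.213 min⁻¹, and the half-life of J by the forward step J + E → Z alone, 2.3 min, is short against that time, with 4.1% of the J charge left against 51% of the D charge. In the flask charged with 0.20 M of J, the same clock taken at 15 min reads 0.0462 min⁻¹, less than 0.202 min⁻¹, but it is no rate there, for D is the limiting reagent: at that time the flask holds 0.100 M of X, 0.100 M of J and 2.40 × 10⁻¹⁰ M of D.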